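The route rests on excising a sulfone bridge from between C4 and C5 (germacrane numbering). The (Z)-C4=C5 alkene and its allylic C15 hydroxymethyl group in the nine-membered oxonine ring (furanone O, C3–C10) are both products of one epoxy-Ramberg–Bäcklund reaction. A ten-membered 1-oxa-4-thiacycle, the cyclic sulfone 23 carrying a spiro-oxirane at C4, is deprotonated at C5; 1,3-displacement opens the epoxide, SO2 leaves, and the ring contracts by one atom while the alkene and the C15 alcohol appear. The precursor comes from a lactate-derived furanone aldehyde, a glyceraldehyde-derived allyl bromide (Barbier union setting C7/C8) and double sulfide alkylation.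

Key step: step 18

Remark: germacrane numbering is used throughout (C1 ketone, C2=C3 furanone alkene, ring O between C3 and C10, C4(=C5)–C15H2OH, C6 lactone carbinol, C7, C8 isobutyrate carbinol, C9, C10 with C14 methyl, C11(=C13)–C12 lactone carbonyl). Aldehyde 10 is assumed to be bought or freshly made from 1,2:5,6-di-O-isopropylidene-D-mannitol.

Step 1
Reactants: 1 (S)-lactic acid; 2 pivalaldehyde
Product: 3 (2S,5S)-2-tert-butyl-5-methyl-1,3-dioxolan-4-one (cis)
Conditions: p-TsOH (cat.), H2SO4 (cat.), pentane, reflux, Dean–Stark; crystallisation from pentane at low temperature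
Reagents that add atoms: none
Why: Acid-catalysed acetalisation with azeotropic water removal should give the dioxolanone, the new acetal centre being set cis to the methyl group and the cis isomer being purified by crystallisation.

Step 2
Reactants: 3 (2S,5S)-2-tert-butyl-5-methyl-1,3-dioxolan-4-one; 4 allyl bromide
Product: 5 (2S,5R)-2-tert-butyl-5-methyl-5-(prop-2-en-1-yl)-1,3-dioxolan-4-one
Conditions: LDA, THF, −78 °C; then 4, −78 → −30 °C
Reagents that add atoms: none
Why: Enolate alkylation with self-regeneration of the stereocentre: the lithium enolate should be allylated anti to the tert-butyl group, giving the quaternary centre (future C10, R) with overall retention of the lactate configuration.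

Step 3
Reactants: 5 (2S,5R)-5-allyl-2-tert-butyl-5-methyl-1,3-dioxolan-4-one; 6 tert-butyldimethyl(prop-2-yn-1-yloxy)silane
Product: 7 (4R)-8-(tert-butyldimethylsilyloxy)-4-hydroxy-4-methyloct-1-en-6-yn-5-one
Conditions: 6, n-BuLi, THF, −78 °C; then 5, −78 °C; aq. NH4Cl
Reagents that add atoms: none
Why: Nucleophilic acyl substitution of the acetal-lactone by the lithium acetylide, whose tetrahedral adduct should survive at −78 °C (no double addition) and collapse on work-up with loss of pivalaldehyde, leaving C10 untouched.

Step 4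
Reactants: 7 (4R)-8-(tert-butyldimethylsilyloxy)-4-hydroxy-4-methyloct-1-en-6-yn-5-one
Product: 8 (2R)-5-[(tert-butyldimethylsilyloxy)methyl]-2-methyl-2-(prop-2-en-1-yl)furan-3(2H)-one
Conditions: Ph3PAuCl (2 mol%), AgOTf (2 mol%), toluene, rt
Reagents that add atoms: none
Why: Gold(I)-catalysed 5-endo-dig hydroalkoxylation of the α′-hydroxy ynone is the standard cycloisomerisation to 3(2H)-furanones and affects no stereocentre.

Step 5
Reactants: 8 (2R)-2-allyl-5-[(tert-butyldimethylsilyloxy)methyl]-2-methylfuran-3(2H)-one
Product: 9 2-[(2R)-5-[(tert-butyldimethylsilyloxy)methyl]-2-methyl-3-oxo-2,3-dihydrofuran-2-yl]acetaldehyde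
Conditions: OsO4 (cat.), NaIO4, 2,6-lutidine, dioxane/H2O, rt
Reagents that add atoms: sodium periodate, [Na+].[O-]I(=O)(=O)=O (terminal oxidant; oxygen delivered through catalytic osmium tetroxide, O=[Os](=O)(=O)=O)
Why: Lemieux–Johnson cleavage, in which OsO4 should dihydroxylate the terminal alkene far faster than the push-pull furanone alkene and periodate cleaves the diol to the C8 aldehyde.

Step 6
Reactants: 10 (R)-2,2-dimethyl-1,3-dioxolane-4-carbaldehyde; 11 tert-butyl acrylate
Product: 12 tert-butyl 2-{[(4R)-2,2-dimethyl-1,3-dioxolan-4-yl](hydroxy)methyl}prop-2-enoate (both carbinol epimers)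
Conditions: DABCO, MeOH (cat.), neat 11, rt
Reagents that add atoms: none
Why: Morita–Baylis–Hillman reaction of the α-alkoxy aldehyde; the new carbinol centre forms unselectively but is destroyed in step 7, and the dioxolane centre (future C6) is retained.

Step 7
Reactants: 12 Morita–Baylis–Hillman alcohol
Product: 13 tert-butyl (2Z)-2-(bromomethyl)-3-[(4S)-2,2-dimethyl-1,3-dioxolan-4-yl]prop-2-enoate
Conditions: NBS, Me2S, CH2Cl2, 0 °C → rt
Reagents that add atoms: N-bromosuccinimide, O=C1CCC(=O)N1Br
Why: SN2′ bromination of the allylic alcohol via its alkoxysulfonium salt under non-acidic conditions should give the thermodynamically favoured (Z)-2-(bromomethyl)enoate without touching the acetonide or the tert-butyl ester.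

Step 8
Reactants: 9 furanone aldehyde; 13 (Z)-allyl bromide
Product: 14 tert-butyl (3R,4R)-3-[(4S)-2,2-dimethyl-1,3-dioxolan-4-yl]-4-hydroxy-2-methylidene-5-[(2R)-5-[(tert-butyldimethylsilyloxy)methyl]-2-methyl-3-oxo-2,3-dihydrofuran-2-yl]pentanoate (C7 R, C8 R)
Conditions: Zn dust, THF/sat. aq. NH4Cl, 0 °C → rt
Reagents that add atoms: none
Why: Zinc Barbier (Dreiding–Schmidt-type) allylation: the (Z)-allylzinc should react at its γ-carbon through a chair transition state with the γ-substituent axial (C7/C8 syn), the aldehyde approaching anti to the allylic C6–O bond of the dioxolane (Felkin–Anh-type 1,2-induction), which sets C7 (R) and C8 (R), while the tert-butyl ester prevents lactonisation onto O8.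

Step 9
Reactants: 14 homoallylic alcohol
Product: 15 8-O-isobutyrate of 14
Conditions: (i-PrCO)2O, DMAP (cat.), pyridine, CH2Cl2, rt
Reagents that add atoms: isobutyric anhydride, CC(C)C(=O)OC(=O)C(C)C
Why: DMAP-catalysed acylation of the secondary alcohol installs the C8 isobutyrate with retention of configuration.

Step 10
Reactants: 15 acrylate isobutyrate
Product: 16 13-(phenylsulfanyl)-11,13-dihydro derivative of 15 (C11 epimers)
Conditions: PhSH, Et3N (cat.), CH2Cl2, rt
Reagents that add atoms: thiophenol, Sc1ccccc1
Why: Base-catalysed thia-Michael addition masks the acrylate, the only acceptor that would intercept the sulfur nucleophiles of step 14; the new C11 centre is irrelevant because the alkene is regenerated in step 18.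

Step 11
Reactants: 16 masked ester
Product: 17 triol (C5-OH, C6-OH and furanyl CH2OH free; tert-butyl ester, isobutyrate and phenylthio group retained)
Conditions: AcOH/THF/H2O (3:1:1), 45 °C
Reagents that add atoms: none
Why: Mild aqueous acidolysis should cleave the terminal acetonide and the primary silyl ether, while the tert-butyl ester resists both cleavage and lactonisation onto the liberated C6 hydroxyl.

Step 12
Reactants: 17 triol
Product: 18 dibromide (C5-Br and furanyl CH2Br; C6-OH free)
Conditions: CBr4, PPh3, CH2Cl2, 0 °C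
Reagents that add atoms: carbon tetrabromide, BrC(Br)(Br)Br
Why: Appel reaction, in which the two primary alcohols should be converted into bromides at 0 °C much faster than the hindered secondary C6 alcohol.

Step 13
Reactants: 18 dibromide
Product: 19 6-O-tert-butyldimethylsilyl ether of 18
Conditions: TBSOTf, 2,6-lutidine, CH2Cl2, −78 → 0 °C
Reagents that add atoms: tert-butyldimethylsilyl triflate, CC(C)(C)[Si](C)(C)OS(=O)(=O)C(F)(F)F
Why: Silylation of the remaining alcohol with the reactive silyl triflate gives an ether that is a poor leaving group beside the later C5 carbanion and that blocks acyl migration from O8.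

Step 14
Reactants: 19 silylated dibromide
Product: 20 ten-membered cyclic sulfide (S bridging C4 and C5; ring O, C3, C4, S, C5–C10)
Conditions: Na2S (3 equiv), DMF, rt → 40 °C, slow addition of 19 (high dilution)
Reagents that add atoms: sodium sulfide, [Na+].[Na+].[S-2]
Why: Double SN2 thioetherification: sulfide should displace the activated furanylmethyl bromide first and the resulting thiolate then closes the ten-membered ring on the primary C5 bromide under high dilution, the acrylate being masked.

Step 15
Reactants: 20 cyclic sulfide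
Product: 21 cyclic sulfone carrying the 13-phenylsulfonyl group
Conditions: mCPBA (5 equiv), NaHCO3, CH2Cl2, 0 °C → rt
Reagents that add atoms: meta-chloroperbenzoic acid, OOC(=O)c1cccc(Cl)c1
Why: Peracid oxidation should take both sulfides to sulfones without epoxidising the electron-poor furanone alkene.

Step 16
Reactants: 21 cyclic sulfone
Product: 22 C4-methylidene cyclic sulfone (vinyl sulfone, C4=C15H2)
Conditions: (CH2O)n, piperidine (cat.), AcOH (cat.), THF, 50 °C
Reagents that add atoms: formaldehyde (from paraformaldehyde), C=O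
Why: Knoevenagel-type methylenation (Mannich addition/elimination) at C4, the only doubly activated methylene (α to the ring sulfone and vinylogously α to the furanone ketone), should give the 1-sulfonylvinyl unit under buffered conditions that leave the β-sulfonyl ester mask intact.

Step 17
Reactants: 22 vinyl sulfone
Product: 23 spiro-epoxy sulfone (oxirane C4–C15–O; C4 epimers)
Conditions: t-BuOOH (decane), K2CO3 (cat.), THF, 0 °C
Reagents that add atoms: tert-butyl hydroperoxide, CC(C)(C)OO
Why: Weitz–Scheffer nucleophilic epoxidation: the peroxide anion should add to the terminal C15 of the doubly activated alkene and the stabilised C4 carbanion closes the oxirane; the C4 configuration is inconsequential because C4 becomes sp2 in step 18.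

Step 18
Reactants: 23 spiro-epoxy sulfone
Product: 24 ring-contracted nine-membered diene (tert-butyl acrylate ester, 6-O-TBS, 8-O-isobutyrate, (Z)-C4=C5, free C15-OH)
Conditions: LiOt-Bu (4 equiv), THF, 0 °C → rt; aq. NH4Cl
Reagents that add atoms: none
Why: Lithium tert-butoxide should deprotonate C5, the only α′ position of the ring sulfone that carries hydrogen (C4 is quaternary); the carbanion attacks C4 in a 1,3-displacement that opens the spiro-oxirane to the C15 alkoxide and forms a thiirane 1,1-dioxide, which loses SO2 cheletropically to give the C4=C5 alkene. The closest known reaction types are the epoxy-Ramberg–Bäcklund synthesis of allylic alcohols from α,β-epoxy sulfones and the Ramberg–Bäcklund ring contraction of ten-membered cyclic α-halo sulfones to nine-membered cycloalkenes. The only ring closed is the transient three-membered episulfone (3-exo-tet), and its extrusion contracts the ten-membered 1-oxa-4-thiacycle to the nine-membered oxonine. No stereocentre is created, and the ring-cis (Z) geometry is enforced by ring size, since an E-cyclononene fused to the furanone would be prohibitively strained. The step needs the displacement to outrun β-elimination at C6, which the poorly leaving silyloxy group and the still open lactone should secure, and the excess base at the same time unmasks the acrylate by E1cB loss of benzenesulfinate from the ester enolate.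

Step 19
Reactants: 24 ring-contracted diene
Product: 25 CNP0176924.3 (target)
Conditions: TFA/CH2Cl2 (1:1), H2O (2%), 0 °C → rt; aq. NaHCO3
Reagents that add atoms: none
Why: Acidolysis should cleave the tert-butyl ester and the C6 silyl ether, and the liberated γ-hydroxy acid closes the trans-fused α-methylene γ-lactone by acyl substitution with retention at C6 and C7.

Compound list
1 | (S)-lactic acid | C[C@H](O)C(=O)O | starting material
2 | pivalaldehyde | CC(C)(C)C=O | starting material
3 | (2S,5S)-2-tert-butyl-5-methyl-1,3-dioxolan-4-one | C[C@@H]1O[C@H](C(C)(C)C)OC1=O | intermediate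
4 | allyl bromide | C=CCBr | starting material
5 | (2S,5R)-2-tert-butyl-5-methyl-5-(prop-2-en-1-yl)-1,3-dioxolan-4-one | C=CC[C@@]1(C)O[C@H](C(C)(C)C)OC1=O | intermediate
6 | tert-butyldimethyl(prop-2-yn-1-yloxy)silane | C#CCO[Si](C)(C)C(C)(C)C | starting material
7 | (4R)-8-(tert-butyldimethylsilyloxy)-4-hydroxy-4-methyloct-1-en-6-yn-5-one | C=CC[C@@](C)(O)C(=O)C#CCO[Si](C)(C)C(C)(C)C | intermediate
8 | (2R)-5-[(tert-butyldimethylsilyloxy)methyl]-2-methyl-2-(prop-2-en-1-yl)furan-3(2H)-one | C=CC[C@@]1(C)OC(CO[Si](C)(C)C(C)(C)C)=CC1=O | intermediate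
9 | 2-[(2R)-5-[(tert-butyldimethylsilyloxy)methyl]-2-methyl-3-oxo-2,3-dihydrofuran-2-yl]acetaldehyde | O=CC[C@@]1(C)OC(CO[Si](C)(C)C(C)(C)C)=CC1=O | intermediate
10 | (R)-2,2-dimethyl-1,3-dioxolane-4-carbaldehyde | O=C[C@H]1COC(C)(C)O1 | starting material
11 | tert-butyl acrylate | C=CC(=O)OC(C)(C)C | starting material
12 | tert-butyl 2-{[(4R)-2,2-dimethyl-1,3-dioxolan-4-yl](hydroxy)methyl}prop-2-enoate (carbinol epimers) | C=C(C(=O)OC(C)(C)C)C(O)[C@H]1COC(C)(C)O1 | intermediate
13 | tert-butyl (2Z)-2-(bromomethyl)-3-[(4S)-2,2-dimethyl-1,3-dioxolan-4-yl]prop-2-enoate | BrC/C(C(=O)OC(C)(C)C)=C\[C@H]1COC(C)(C)O1 | intermediate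
14 | Barbier adduct, tert-butyl (3R,4R)-3-[(4S)-dioxolanyl]-4-hydroxy-2-methylidene-5-[(2R)-furanonyl]pentanoate | C=C(C(=O)OC(C)(C)C)[C@@H]([C@H]1COC(C)(C)O1)[C@H](O)C[C@@]2(C)OC(CO[Si](C)(C)C(C)(C)C)=CC2=O | intermediate
15 | 8-O-isobutyrate of 14 | C=C(C(=O)OC(C)(C)C)[C@@H]([C@H]1COC(C)(C)O1)[C@H](OC(=O)C(C)C)C[C@@]2(C)OC(CO[Si](C)(C)C(C)(C)C)=CC2=O | intermediate
16 | 13-phenylthio-masked ester (C11 epimers) | O=C(OC(C)(C)C)C(CSc1ccccc1)[C@@H]([C@H]2COC(C)(C)O2)[C@H](OC(=O)C(C)C)C[C@@]3(C)OC(CO[Si](C)(C)C(C)(C)C)=CC3=O | intermediate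
17 | triol (C5-OH, C6-OH, furanyl CH2OH) | O=C(OC(C)(C)C)C(CSc1ccccc1)[C@@H]([C@H](O)CO)[C@H](OC(=O)C(C)C)C[C@@]3(C)OC(CO)=CC3=O | intermediate
18 | dibromide with free C6-OH | O=C(OC(C)(C)C)C(CSc1ccccc1)[C@@H]([C@H](O)CBr)[C@H](OC(=O)C(C)C)C[C@@]3(C)OC(CBr)=CC3=O | intermediate
19 | 6-O-TBS dibromide | O=C(OC(C)(C)C)C(CSc1ccccc1)[C@@H]([C@H](O[Si](C)(C)C(C)(C)C)CBr)[C@H](OC(=O)C(C)C)C[C@@]3(C)OC(CBr)=CC3=O | intermediate
20 | ten-membered cyclic sulfide | O=C(OC(C)(C)C)C(CSc1ccccc1)[C@H]2[C@H](O[Si](C)(C)C(C)(C)C)CSCC3=CC(=O)[C@@](C)(C[C@H]2OC(=O)C(C)C)O3 | intermediate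
21 | ten-membered cyclic sulfone with 13-phenylsulfonyl mask | O=C(OC(C)(C)C)C(CS(=O)(=O)c1ccccc1)[C@H]2[C@H](O[Si](C)(C)C(C)(C)C)CS(=O)(=O)CC3=CC(=O)[C@@](C)(C[C@H]2OC(=O)C(C)C)O3 | intermediate
22 | C4-methylidene cyclic sulfone | O=C(OC(C)(C)C)C(CS(=O)(=O)c1ccccc1)[C@H]2[C@H](O[Si](C)(C)C(C)(C)C)CS(=O)(=O)C(=C)C3=CC(=O)[C@@](C)(C[C@H]2OC(=O)C(C)C)O3 | intermediate
23 | spiro-epoxy sulfone (C4 epimers) | O=C(OC(C)(C)C)C(CS(=O)(=O)c1ccccc1)[C@H]2[C@H](O[Si](C)(C)C(C)(C)C)CS(=O)(=O)C4(CO4)C3=CC(=O)[C@@](C)(C[C@H]2OC(=O)C(C)C)O3 | intermediate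
24 | ring-contracted diene, tert-butyl ester, 6-O-TBS, 15-OH | C=C(C(=O)OC(C)(C)C)[C@H]2[C@H](O[Si](C)(C)C(C)(C)C)/C=C(/CO)C3=CC(=O)[C@@](C)(C[C@H]2OC(=O)C(C)C)O3 | intermediate
25 | CNP0176924.3 (8-O-isobutyryl furanoheliangolide; 6R,7R,8R,10R) | C=C1C(=O)O[C@@H]2/C=C(/CO)C3=CC(=O)[C@@](C)(C[C@@H](OC(=O)C(C)C)[C@@H]12)O3 | target

Total step count: 19. Longest linear sequence: 17 steps (steps 1–5 and 8–19, from lactic acid); steps 6–7 form the second branch.

Steps most likely to fail

Step 18 (key step). The spiro-oxirane may be consumed by the alkoxide base or by liberated sulfinate, or the C5 carbanion may expel the C6 silyloxide, before the 1,3-displacement takes place. The fallback sets out from 22 and returns at 25. Conjugate addition of 4-methoxybenzyl alcohol to the vinyl sulfone (cat. Cs2CO3, THF, 0 °C), with chlorination of the resulting stabilised C4 carbanion by N-chlorosuccinimide in the same flask, should give the C4-chloro C4-[(4-methoxybenzyloxy)methyl] sulfone F1. A classical Ramberg–Bäcklund reaction (KOt-Bu, THF, −78 → 0 °C), now with chloride as the leaving group on C4, should give the ring-contracted 15-O-PMB ether F2 with the acrylate unmasked. TFA with anisole then removes the PMB, TBS and tert-butyl groups and closes the lactone to 25.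

Step 14. Intermolecular S-alkylation (oligomerisation) may outrun ring closure, because the fast first and the slow second C–S bond formation share one flask. The fallback sets out from 19 and returns at 20. Potassium thioacetate (1 equiv, THF, 0 °C) should substitute only the activated furanylmethyl bromide to give the thioacetate F3. Methanolysis with K2CO3 in degassed MeOH/THF, added slowly at high dilution, releases the thiolate with no free sulfide present, and this closes the ring on the C5 bromide to give 20.

Step 8. Simple diastereoselection may be poor or reversed (anti instead of syn), or the reagent control may be mismatched with the remote C10 centre, giving the C8 epimer.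

Further compounds
F1 | step 18 | C4-chloro C4-[(4-methoxybenzyloxy)methyl] cyclic sulfone | O=C(OC(C)(C)C)C(CS(=O)(=O)c1ccccc1)[C@H]2[C@H](O[Si](C)(C)C(C)(C)C)CS(=O)(=O)C(Cl)(COCc4ccc(OC)cc4)C3=CC(=O)[C@@](C)(C[C@H]2OC(=O)C(C)C)O3
F2 | step 18 | 15-O-(4-methoxybenzyl) ether of 24 | C=C(C(=O)OC(C)(C)C)[C@H]2[C@H](O[Si](C)(C)C(C)(C)C)/C=C(/COCc4ccc(OC)cc4)C3=CC(=O)[C@@](C)(C[C@H]2OC(=O)C(C)C)O3
F3 | step 14 | furanylmethyl thioacetate with C5 bromide retained | O=C(OC(C)(C)C)C(CSc1ccccc1)[C@@H]([C@H](O[Si](C)(C)C(C)(C)C)CBr)[C@H](OC(=O)C(C)C)C[C@@]3(C)OC(CSC(C)=O)=CC3=O
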